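**Retrosynthetic overview**
1. Germacranolide numbering is used: carbocycle C1–C10 (ring-cis olefins C1=C10 and C4=C5, C14H2OH on C10, C15H2OH on C4), lactone C7–C11(=C13H2)–C12(=O)–O–C8, tiglate on O6. The end game from bicyclic lactone 20 is O6 desilylation, tigloylation and removal of the two primary silyl ethers.
2. Key disconnection: the ten-membered carbocycle and the γ-lactone are opened together at C7–C8 and C11–C12 (with C12–O) to the acyclic allenyl aldehyde 19 plus CO, i.e. a macrocyclising allene–aldehyde–CO [2+2+1] cycloaddition (hetero-Pauson–Khand type).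
3. Enabling feature: the α-methylene-γ-butyrolactone O–C8–C7–C11(=C13H2)–C12(=O), fused to the ten-membered ring at C7–C8, is the exact retron of a terminal allene (C7=C11=C13), an aldehyde (C8=O) and CO. The two ring-cis trisubstituted olefins fold the open chain, and the C6 silyloxy stereocentre next to the allene relays C7 and C8.
4. Precursor 19: the allene comes from Crabbé homologation of a propargylic alcohol whose C6 centre is set by catalytic asymmetric alkynylation of enal 11. The C8–C6 chain comes from two copies of one (Z)-iodoallylic alcohol 4 (from but-2-yne-1,4-diol), joined by a Negishi coupling (C9–C10) and a B-alkyl Suzuki coupling (C3–C4).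
5. Ring order: no ring is formed before step 12; there the ten-membered carbocycle (C7–C8) and the γ-lactone (C11–C12, C12–O) close in the same operation.

Key step: step 12

Abbreviations: TBDPS = tert-butyldiphenylsilyl, TES = triethylsilyl.
Remark on the chemistry: the (S,S)-ProPhenol ligand is assumed to deliver the alkyne to the enal face that gives the (3R)-carbinol 13; should the sense be the opposite, the (R,R)-ligand is used and nothing else changes.

Step 1
Reactants: 1 but-2-yne-1,4-diol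
Product: 2 4-(TBDPS-oxy)but-2-yn-1-ol
Conditions: TBDPSCl (1 equiv), imidazole, 1 (4 equiv), DMF, 0 °C to rt
Reagents that add atoms: tert-butyl(chloro)diphenylsilane, CC(C)(C)[Si](Cl)(c1ccccc1)c1ccccc1
Why: Statistical monosilylation (silyl ether formation) of a symmetrical diol used in excess should give the mono-ether; no stereocentre is involved.

Step 2
Reactants: 2 4-(TBDPS-oxy)but-2-yn-1-ol
Product: 4 (2Z)-4-(TBDPS-oxy)-3-iodobut-2-en-1-ol, via cyclic alkenylalanate 3 (not isolated)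
Conditions: NaAlH2(OCH2CH2OMe)2 (1.5 equiv), THF, 0 °C to rt; then I2, THF, −78 °C to 0 °C
Reagents that add atoms: iodine, II
Why: Hydroxyl-directed anti-hydroalumination of the propargylic alcohol puts aluminium on the distal carbon and iodinolysis with retention should give the (Z)-iodoalkene (I cis to CH2OH), which fixes the ring-cis olefin geometry that is used twice.

Step 3
Reactants: 4 (2Z)-4-(TBDPS-oxy)-3-iodobut-2-en-1-ol; 5 (1,3-dioxolan-2-ylmethyl)zinc bromide
Product: 6 (2E)-4-(TBDPS-oxy)-3-(1,3-dioxolan-2-ylmethyl)but-2-en-1-ol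
Conditions: 5 (2.5 equiv), Pd(PPh3)4 (5 mol%), THF, 45 °C
Reagents that add atoms: none
Why: Negishi cross-coupling of the alkenyl iodide with the alkylzinc halide proceeds with retention of olefin geometry and installs C9 and the masked C8 aldehyde (the descriptor changes to E only because of the CIP priorities).

Step 4
Reactants: 6 (2E)-4-(TBDPS-oxy)-3-(1,3-dioxolan-2-ylmethyl)but-2-en-1-ol
Product: 7 (2E)-4-(TBDPS-oxy)-3-(1,3-dioxolan-2-ylmethyl)but-2-enal
Conditions: MnO2 (20 equiv), CH2Cl2, rt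
Reagents that add atoms: none
Why: Allylic oxidation with MnO2 stops at the enal under neutral conditions, so the olefin geometry, the acetal and the silyl ether should be kept.

Step 5
Reactants: 7 (2E)-4-(TBDPS-oxy)-3-(1,3-dioxolan-2-ylmethyl)but-2-enal
Product: 8 tert-butyl{[(2E)-2-(1,3-dioxolan-2-ylmethyl)penta-2,4-dien-1-yl]oxy}diphenylsilane
Conditions: Ph3PCH3Br (1.5 equiv), NaN(SiMe3)2 (1.4 equiv), THF, 0 °C; then 7, −78 °C to 0 °C
Reagents that add atoms: methyltriphenylphosphonium bromide, C[P+](c1ccccc1)(c1ccccc1)c1ccccc1.[Br-]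
Why: Wittig methylenation of the enal with the unstabilised ylide at low temperature should give the terminal diene without touching the trisubstituted olefin.

Step 6
Reactants: 8 tert-butyl{[(2E)-2-(1,3-dioxolan-2-ylmethyl)penta-2,4-dien-1-yl]oxy}diphenylsilane; 4 (2Z)-4-(TBDPS-oxy)-3-iodobut-2-en-1-ol
Product: 10 (2E,6E)-3,7-bis(TBDPS-oxymethyl)-8-(1,3-dioxolan-2-yl)octa-2,6-dien-1-ol, via B-alkyl-9-BBN borane 9 (not isolated)
Conditions: 9-BBN (1.2 equiv), THF, 0 °C to rt; then 4, PdCl2(dppf) (5 mol%), AsPh3 (10 mol%), Cs2CO3 (3 equiv), DMF/H2O, rt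
Reagents that add atoms: none
Why: 9-BBN adds anti-Markovnikov to the monosubstituted terminal olefin of the diene, and the B-alkyl Suzuki–Miyaura coupling with iodide 4 forms C3–C4 with retention, so the second ring-cis olefin is carried in intact.

Step 7
Reactants: 10 (2E,6E)-3,7-bis(TBDPS-oxymethyl)-8-(1,3-dioxolan-2-yl)octa-2,6-dien-1-ol
Product: 11 (2E,6E)-3,7-bis(TBDPS-oxymethyl)-8-(1,3-dioxolan-2-yl)octa-2,6-dienal
Conditions: MnO2 (20 equiv), CH2Cl2, rt
Reagents that add atoms: none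
Why: Chemoselective MnO2 oxidation of the allylic alcohol should give the enal without isomerising the β,β-disubstituted olefin.

Step 8
Reactants: 11 (2E,6E)-3,7-bis(TBDPS-oxymethyl)-8-(1,3-dioxolan-2-yl)octa-2,6-dienal; 12 ethynyl(trimethyl)silane
Product: 13 (3R,4E,8E)-5,9-bis(TBDPS-oxymethyl)-10-(1,3-dioxolan-2-yl)-1-(trimethylsilyl)deca-4,8-dien-1-yn-3-ol
Conditions: 12 (3 equiv), ZnMe2 (3 equiv), (S,S)-ProPhenol (20 mol%), Ph3PO (40 mol%), toluene, 4 °C
Reagents that add atoms: none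
Why: Zinc–ProPhenol-catalysed asymmetric alkynylation of the enal, in which the chiral dinuclear zinc complex delivers the alkynyl group to one aldehyde face, sets C6 as the only stereocentre made by catalysis.

Step 9
Reactants: 13 (3R,4E,8E)-5,9-bis(TBDPS-oxymethyl)-10-(1,3-dioxolan-2-yl)-1-(trimethylsilyl)deca-4,8-dien-1-yn-3-ol
Product: 14 (3R,4E,8E)-5,9-bis(TBDPS-oxymethyl)-10-(1,3-dioxolan-2-yl)deca-4,8-dien-1-yn-3-ol
Conditions: K2CO3 (0.5 equiv), MeOH, 0 °C to rt
Reagents that add atoms: none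
Why: Base-mediated protodesilylation of the alkynylsilane should free the terminal alkyne without touching the carbinol, the acetal or the TBDPS ethers.

Step 10
Reactants: 14 (3R,4E,8E)-5,9-bis(TBDPS-oxymethyl)-10-(1,3-dioxolan-2-yl)deca-4,8-dien-1-yn-3-ol
Product: 16 (4S,5E,9E)-6,10-bis(TBDPS-oxymethyl)-11-(1,3-dioxolan-2-yl)undeca-1,2,5,9-tetraen-4-ol, via propargylic Mannich base 15 (not isolated)
Conditions: (CH2O)n (2.5 equiv), CuI (0.5 equiv), dicyclohexylamine (1.8 equiv), 1,4-dioxane, 100 °C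
Reagents that add atoms: paraformaldehyde (as formaldehyde), C=O
Why: Crabbé homologation, a copper-mediated Mannich reaction of the terminal alkyne followed by 1,5-hydride transfer and loss of the imine, should give the terminal allene; the carbinol centre is not involved (its descriptor changes to S only through the CIP priorities).

Step 11
Reactants: 16 (4S,5E,9E)-6,10-bis(TBDPS-oxymethyl)-11-(1,3-dioxolan-2-yl)undeca-1,2,5,9-tetraen-4-ol
Product: 19 (3E,7E,9S)-3,7-bis(TBDPS-oxymethyl)-9-(TES-oxy)dodeca-3,7,10,11-tetraenal, via TES ether acetal 17 (not isolated), via collidinium salt 18 (not isolated)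
Conditions: TESOTf (4 equiv), 2,4,6-collidine (6 equiv), CH2Cl2, 0 °C; then H2O, 0 °C to rt; used at once
Reagents that add atoms: triethylsilyl trifluoromethanesulfonate, CC[Si](CC)(CC)OS(=O)(=O)C(F)(F)F; water, O
Why: Silyl triflate–collidine chemistry silylates O6 and opens the dioxolane to a collidinium salt that water converts to the aldehyde (acetal cleavage without protic acid), which should keep the β,γ-olefin out of conjugation and all silyl ethers in place.

Step 12
Reactants: 19 (3E,7E,9S)-3,7-bis(TBDPS-oxymethyl)-9-(TES-oxy)dodeca-3,7,10,11-tetraenal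
Product: 20 (3aR,4R,5E,9E,11aS)-6,10-bis(TBDPS-oxymethyl)-3-methylidene-4-(TES-oxy)-3a,4,7,8,11,11a-hexahydrocyclodeca[b]furan-2(3H)-one
Conditions: Mo(CO)6 (1.5 equiv), DMSO (10 equiv), toluene, 100 °C, 19 added over 12 h (final 0.002 M)
Reagents that add atoms: hexacarbonylmolybdenum (one CO), [Mo].[C-]#[O+].[C-]#[O+].[C-]#[O+].[C-]#[O+].[C-]#[O+].[C-]#[O+]
Why: Proposed new method: macrocyclising hetero-Pauson–Khand reaction, in which DMSO strips CO from Mo(CO)6, zerovalent molybdenum binds the allene and the aldehyde of 19, oxidative cyclisation forms C7–C8 and an oxamolybdacyclopentane with the metal on C11, CO insertion forms C11–C12 and reductive elimination closes C12–O. The closest known reaction type is the Mo(CO)6/DMSO-mediated (or Ru3(CO)12-catalysed) cyclocarbonylation of short-tethered allenyl aldehydes to bicyclic α-methylene-γ-butyrolactones with five- and six-membered carbocycles; what is new is the ten-membered closure, for which nickel-mediated macrocyclic alkyne–aldehyde oxidative cyclisations are the nearest support. The carbocycle closes 10-exo-trig at C7 (the C11=C13 unit stays exocyclic), eased by the two ring-cis olefins that put four sp2 carbons into the chain and fold it, and the lactone closes as the five-membered ring of the [2+2+1] event. C7 is controlled by C6: with H6 eclipsing the allene (least A1,3 strain) the aldehyde carbon is delivered anti to the bulky OSiEt3 group, and C8 follows because the C9 chain takes the position trans to C6 on the five-membered metallacycle, the arrangement that lets the bridge between C6 and C9 span without eclipsing, so that the trans-fused (6R,7R,8S) lactone should result. The step needs the internal allene π-bond (C7=C11) to react in preference to the terminal one and ring closure to outrun oligomerisation: the first rests on the preference of molybdenum for the internal π-bond of CH2-terminated allenes and on the strain of the bridged twelve-membered lactone with a bridgehead olefin that attack at C13 would give, the second on slow addition at about 2 mM.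

Step 13
Reactants: 20 (3aR,4R,5E,9E,11aS)-6,10-bis(TBDPS-oxymethyl)-3-methylidene-4-(TES-oxy)-3a,4,7,8,11,11a-hexahydrocyclodeca[b]furan-2(3H)-one
Product: 21 (3aS,4R,5E,9E,11aS)-6,10-bis(TBDPS-oxymethyl)-4-hydroxy-3-methylidene-3a,4,7,8,11,11a-hexahydrocyclodeca[b]furan-2(3H)-one
Conditions: pyridinium p-toluenesulfonate (0.2 equiv), MeOH/CH2Cl2 1:1, 0 °C
Reagents that add atoms: none
Why: Acid-catalysed methanolysis (silyl ether cleavage) removes the secondary triethylsilyl ether much faster than the two primary TBDPS ethers; no stereocentre changes (the 3a descriptor changes only through the CIP priorities).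

Step 14
Reactants: 21 (3aS,4R,5E,9E,11aS)-6,10-bis(TBDPS-oxymethyl)-4-hydroxy-3-methylidene-3a,4,7,8,11,11a-hexahydrocyclodeca[b]furan-2(3H)-one; 22 (2E)-2-methylbut-2-enoyl chloride
Product: 23 (3aR,4R,5E,9E,11aS)-6,10-bis(TBDPS-oxymethyl)-3-methylidene-2-oxo-2,3,3a,4,7,8,11,11a-octahydrocyclodeca[b]furan-4-yl (2E)-2-methylbut-2-enoate
Conditions: 22 (2 equiv), Et3N (3 equiv), DMAP (0.2 equiv), CH2Cl2, 0 °C to rt
Reagents that add atoms: none
Why: DMAP-catalysed acylation of the secondary allylic alcohol with the acid chloride should give the tiglate with retention at C6 and without E/Z isomerisation of the acyl group.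

Step 15
Reactants: 23 (3aR,4R,5E,9E,11aS)-6,10-bis(TBDPS-oxymethyl)-3-methylidene-2-oxo-2,3,3a,4,7,8,11,11a-octahydrocyclodeca[b]furan-4-yl (2E)-2-methylbut-2-enoate
Product: 24 (3aR,4R,5E,9E,11aS)-6,10-bis(hydroxymethyl)-3-methylidene-2-oxo-2,3,3a,4,7,8,11,11a-octahydrocyclodeca[b]furan-4-yl (2E)-2-methylbut-2-enoate
Conditions: HF·pyridine (excess), pyridine, THF, 0 °C to rt
Reagents that add atoms: none
Why: Fluoride-mediated desilylation under buffered, weakly acidic conditions cleaves both primary silyl ethers and should leave the tiglate, the α-methylene lactone and the olefins untouched.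

**Compound list**
1 | but-2-yne-1,4-diol | OCC#CCO | starting material
2 | 4-[(tert-butyldiphenylsilyl)oxy]but-2-yn-1-ol | OCC#CCO[Si](c1ccccc1)(c1ccccc1)C(C)(C)C | intermediate
3 | sodium cyclic alkenylalanate from anti-hydroalumination of 2 (five-membered O–Al–C ring, two 2-methoxyethoxy groups on Al) | [Na+].COCCO[Al-]1(OCCOC)OCC=C1CO[Si](c2ccccc2)(c2ccccc2)C(C)(C)C | intermediate
4 | (2Z)-4-[(tert-butyldiphenylsilyl)oxy]-3-iodobut-2-en-1-ol | I/C(CO[Si](c1ccccc1)(c1ccccc1)C(C)(C)C)=C\CO | intermediate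
5 | (1,3-dioxolan-2-ylmethyl)zinc bromide | Br[Zn]CC1OCCO1 | starting material
6 | (2E)-4-[(tert-butyldiphenylsilyl)oxy]-3-(1,3-dioxolan-2-ylmethyl)but-2-en-1-ol | O1CCOC1C/C(CO[Si](c2ccccc2)(c2ccccc2)C(C)(C)C)=C\CO | intermediate
7 | (2E)-4-[(tert-butyldiphenylsilyl)oxy]-3-(1,3-dioxolan-2-ylmethyl)but-2-enal | O1CCOC1C/C(CO[Si](c2ccccc2)(c2ccccc2)C(C)(C)C)=C\C=O | intermediate
8 | tert-butyl{[(2E)-2-(1,3-dioxolan-2-ylmethyl)penta-2,4-dien-1-yl]oxy}diphenylsilane | O1CCOC1C/C(CO[Si](c2ccccc2)(c2ccccc2)C(C)(C)C)=C\C=C | intermediate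
9 | 9-[(3E)-5-[(tert-butyldiphenylsilyl)oxy]-4-(1,3-dioxolan-2-ylmethyl)pent-3-en-1-yl]-9-borabicyclo[3.3.1]nonane | O1CCOC1C/C(CO[Si](c2ccccc2)(c2ccccc2)C(C)(C)C)=C\CCB1C2CCCC1CCC2 | intermediate
10 | (2E,6E)-3,7-bis{[(tert-butyldiphenylsilyl)oxy]methyl}-8-(1,3-dioxolan-2-yl)octa-2,6-dien-1-ol | O1CCOC1C/C(CO[Si](c2ccccc2)(c2ccccc2)C(C)(C)C)=C\CC/C(CO[Si](c2ccccc2)(c2ccccc2)C(C)(C)C)=C\CO | intermediate
11 | (2E,6E)-3,7-bis{[(tert-butyldiphenylsilyl)oxy]methyl}-8-(1,3-dioxolan-2-yl)octa-2,6-dienal | O1CCOC1C/C(CO[Si](c2ccccc2)(c2ccccc2)C(C)(C)C)=C\CC/C(CO[Si](c2ccccc2)(c2ccccc2)C(C)(C)C)=C\C=O | intermediate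
12 | ethynyl(trimethyl)silane | C#C[Si](C)(C)C | starting material
13 | (3R,4E,8E)-5,9-bis{[(tert-butyldiphenylsilyl)oxy]methyl}-10-(1,3-dioxolan-2-yl)-1-(trimethylsilyl)deca-4,8-dien-1-yn-3-ol | O1CCOC1C/C(CO[Si](c2ccccc2)(c2ccccc2)C(C)(C)C)=C\CC/C(CO[Si](c2ccccc2)(c2ccccc2)C(C)(C)C)=C\[C@@H](O)C#C[Si](C)(C)C | intermediate
14 | (3R,4E,8E)-5,9-bis{[(tert-butyldiphenylsilyl)oxy]methyl}-10-(1,3-dioxolan-2-yl)deca-4,8-dien-1-yn-3-ol | O1CCOC1C/C(CO[Si](c2ccccc2)(c2ccccc2)C(C)(C)C)=C\CC/C(CO[Si](c2ccccc2)(c2ccccc2)C(C)(C)C)=C\[C@@H](O)C#C | intermediate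
15 | (4R,5E,9E)-6,10-bis{[(tert-butyldiphenylsilyl)oxy]methyl}-1-(dicyclohexylamino)-11-(1,3-dioxolan-2-yl)undeca-5,9-dien-2-yn-4-ol | O1CCOC1C/C(CO[Si](c2ccccc2)(c2ccccc2)C(C)(C)C)=C\CC/C(CO[Si](c2ccccc2)(c2ccccc2)C(C)(C)C)=C\[C@@H](O)C#CCN(C3CCCCC3)C3CCCCC3 | intermediate
16 | (4S,5E,9E)-6,10-bis{[(tert-butyldiphenylsilyl)oxy]methyl}-11-(1,3-dioxolan-2-yl)undeca-1,2,5,9-tetraen-4-ol | O1CCOC1C/C(CO[Si](c2ccccc2)(c2ccccc2)C(C)(C)C)=C\CC/C(CO[Si](c2ccccc2)(c2ccccc2)C(C)(C)C)=C\[C@@H](O)C=C=C | intermediate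
17 | {[(4S,5E,9E)-6,10-bis{[(tert-butyldiphenylsilyl)oxy]methyl}-11-(1,3-dioxolan-2-yl)undeca-1,2,5,9-tetraen-4-yl]oxy}triethylsilane | O1CCOC1C/C(CO[Si](c2ccccc2)(c2ccccc2)C(C)(C)C)=C\CC/C(CO[Si](c2ccccc2)(c2ccccc2)C(C)(C)C)=C\[C@@H](O[Si](CC)(CC)CC)C=C=C | intermediate
18 | 2,4,6-trimethylpyridinium triflate N-bonded to C8 of the ring-opened acetal of 17 (C8 also carries OCH2CH2OTES; mixture at C8) | Cc1cc(C)[n+](C(OCCO[Si](CC)(CC)CC)C/C(CO[Si](c2ccccc2)(c2ccccc2)C(C)(C)C)=C\CC/C(CO[Si](c2ccccc2)(c2ccccc2)C(C)(C)C)=C\[C@@H](O[Si](CC)(CC)CC)C=C=C)c(C)c1.[O-]S(=O)(=O)C(F)(F)F | intermediate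
19 | (3E,7E,9S)-3,7-bis{[(tert-butyldiphenylsilyl)oxy]methyl}-9-[(triethylsilyl)oxy]dodeca-3,7,10,11-tetraenal | O=CC/C(CO[Si](c1ccccc1)(c1ccccc1)C(C)(C)C)=C\CC/C(CO[Si](c1ccccc1)(c1ccccc1)C(C)(C)C)=C\[C@@H](O[Si](CC)(CC)CC)C=C=C | intermediate
20 | (3aR,4R,5E,9E,11aS)-6,10-bis{[(tert-butyldiphenylsilyl)oxy]methyl}-3-methylidene-4-[(triethylsilyl)oxy]-3a,4,7,8,11,11a-hexahydrocyclodeca[b]furan-2(3H)-one | C=C1C(=O)O[C@H]2C/C(CO[Si](c3ccccc3)(c3ccccc3)C(C)(C)C)=C\CC/C(CO[Si](c3ccccc3)(c3ccccc3)C(C)(C)C)=C\[C@@H](O[Si](CC)(CC)CC)[C@H]12 | intermediate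
21 | (3aS,4R,5E,9E,11aS)-6,10-bis{[(tert-butyldiphenylsilyl)oxy]methyl}-4-hydroxy-3-methylidene-3a,4,7,8,11,11a-hexahydrocyclodeca[b]furan-2(3H)-one | C=C1C(=O)O[C@H]2C/C(CO[Si](c3ccccc3)(c3ccccc3)C(C)(C)C)=C\CC/C(CO[Si](c3ccccc3)(c3ccccc3)C(C)(C)C)=C\[C@@H](O)[C@H]12 | intermediate
22 | (2E)-2-methylbut-2-enoyl chloride (tigloyl chloride) | C/C=C(\C)C(Cl)=O | starting material
23 | (3aR,4R,5E,9E,11aS)-6,10-bis{[(tert-butyldiphenylsilyl)oxy]methyl}-3-methylidene-2-oxo-2,3,3a,4,7,8,11,11a-octahydrocyclodeca[b]furan-4-yl (2E)-2-methylbut-2-enoate | C=C1C(=O)O[C@H]2C/C(CO[Si](c3ccccc3)(c3ccccc3)C(C)(C)C)=C\CC/C(CO[Si](c3ccccc3)(c3ccccc3)C(C)(C)C)=C\[C@@H](OC(=O)/C(C)=C/C)[C@H]12 | intermediate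
24 | (3aR,4R,5E,9E,11aS)-6,10-bis(hydroxymethyl)-3-methylidene-2-oxo-2,3,3a,4,7,8,11,11a-octahydrocyclodeca[b]furan-4-yl (2E)-2-methylbut-2-enoate | C=C1C(=O)O[C@H]2C/C(CO)=C\CC/C(CO)=C\[C@@H](OC(=O)/C(C)=C/C)[C@H]12 | target

**Summary**
Total step count: 15. Longest linear sequence: 15 steps (1 to 24; iodide 4 enters twice, in steps 3 and 6).

Three steps most likely to fail:

1. Step 12. Ring closure may lose to oligomerisation, the terminal allene π-bond may react instead of the internal one, or facial selectivity at C7 and C8 may be poor. The fallback uses known reaction types, sets out from 11 and comes back at 20. Enal 11 is alkynylated under the step 8 conditions with trimethyl(prop-2-yn-1-yl)silane in place of 12 to give the propargylic alcohol F1. Hydroxyl-directed anti-hydroalumination and iodination (NaAlH2(OCH2CH2OMe)2, THF, 0 °C; then I2, −78 °C) give the (Z)-2-iodoallylsilane F2. TESOTf/2,4,6-collidine and then water, as in step 11, give the silyl-protected aldehyde F3. An intramolecular Hosomi–Sakurai allylation (BF3·OEt2, CH2Cl2, −78 °C, high dilution) closes the ten-membered ring at C7–C8 by SE2′ attack of the allylsilane and should give the 2-iodoallyl carbinol F4. Carbonylative lactonisation catalysed by Pd(PPh3)4 (CO 1 atm, K2CO3, THF, 60 °C) then forms C11–C12 and C12–O and returns to 20.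

2. Step 8. Enantioselectivity may be low, or the β,β-disubstituted enal may isomerise from Z to E chain geometry under the zinc conditions. The fallback sets out from 11 and comes back at 13. Addition of LiC≡CSiMe3 (from 12 and n-butyllithium, THF, −78 °C) to 11 gives the racemic alcohol F5, MnO2 oxidation gives the ynone F6, and Midland reduction with (R)-Alpine-Borane (B-isopinocampheyl-9-BBN from (+)-α-pinene), in which the alkynyl group is the small substituent, should give 13.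

3. Step 13. During selective desilylation and the acylation that follows, the lactone acyl group may migrate from O8 to the freed O6 hydroxyl, or the primary silyl ethers may be partly lost. The fallback sets out from 16 and comes back at 23, with the tiglate put on before ring closure. Alcohol 16 is acylated with 22 (Et3N, DMAP, CH2Cl2) to the allenyl tiglate F7, the acetal is opened with TESOTf/2,4,6-collidine and then water to the aldehyde F8, and the step 12 conditions close both rings to give 23 directly, so that a free O6 hydroxyl never sits next to the lactone.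

**Further compounds**
F1 | step 12 | (4R,5E,9E)-6,10-bis{[(tert-butyldiphenylsilyl)oxy]methyl}-11-(1,3-dioxolan-2-yl)-1-(trimethylsilyl)undeca-5,9-dien-2-yn-4-ol | O1CCOC1C/C(CO[Si](c2ccccc2)(c2ccccc2)C(C)(C)C)=C\CC/C(CO[Si](c2ccccc2)(c2ccccc2)C(C)(C)C)=C\[C@@H](O)C#CC[Si](C)(C)C
F2 | step 12 | (2Z,4R,5E,9E)-6,10-bis{[(tert-butyldiphenylsilyl)oxy]methyl}-11-(1,3-dioxolan-2-yl)-2-iodo-1-(trimethylsilyl)undeca-2,5,9-trien-4-ol | O1CCOC1C/C(CO[Si](c2ccccc2)(c2ccccc2)C(C)(C)C)=C\CC/C(CO[Si](c2ccccc2)(c2ccccc2)C(C)(C)C)=C\[C@@H](O)/C=C(\I)C[Si](C)(C)C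
F3 | step 12 | (3E,7E,9R,10Z)-3,7-bis{[(tert-butyldiphenylsilyl)oxy]methyl}-11-iodo-9-[(triethylsilyl)oxy]-12-(trimethylsilyl)dodeca-3,7,10-trienal | O=CC/C(CO[Si](c1ccccc1)(c1ccccc1)C(C)(C)C)=C\CC/C(CO[Si](c1ccccc1)(c1ccccc1)C(C)(C)C)=C\[C@@H](O[Si](CC)(CC)CC)/C=C(\I)C[Si](C)(C)C
F4 | step 12 | (1S,2R,3R,4E,8E)-5,9-bis{[(tert-butyldiphenylsilyl)oxy]methyl}-2-(1-iodoethenyl)-3-[(triethylsilyl)oxy]cyclodeca-4,8-dien-1-ol | O[C@H]1C/C(CO[Si](c2ccccc2)(c2ccccc2)C(C)(C)C)=C\CC/C(CO[Si](c2ccccc2)(c2ccccc2)C(C)(C)C)=C\[C@@H](O[Si](CC)(CC)CC)[C@@H]1C(I)=C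
F5 | step 8 | racemic (4E,8E)-5,9-bis{[(tert-butyldiphenylsilyl)oxy]methyl}-10-(1,3-dioxolan-2-yl)-1-(trimethylsilyl)deca-4,8-dien-1-yn-3-ol | O1CCOC1C/C(CO[Si](c2ccccc2)(c2ccccc2)C(C)(C)C)=C\CC/C(CO[Si](c2ccccc2)(c2ccccc2)C(C)(C)C)=C\C(O)C#C[Si](C)(C)C
F6 | step 8 | (4E,8E)-5,9-bis{[(tert-butyldiphenylsilyl)oxy]methyl}-10-(1,3-dioxolan-2-yl)-1-(trimethylsilyl)deca-4,8-dien-1-yn-3-one | O1CCOC1C/C(CO[Si](c2ccccc2)(c2ccccc2)C(C)(C)C)=C\CC/C(CO[Si](c2ccccc2)(c2ccccc2)C(C)(C)C)=C\C(=O)C#C[Si](C)(C)C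
F7 | step 13 | (4S,5E,9E)-6,10-bis{[(tert-butyldiphenylsilyl)oxy]methyl}-11-(1,3-dioxolan-2-yl)undeca-1,2,5,9-tetraen-4-yl (2E)-2-methylbut-2-enoate | O1CCOC1C/C(CO[Si](c2ccccc2)(c2ccccc2)C(C)(C)C)=C\CC/C(CO[Si](c2ccccc2)(c2ccccc2)C(C)(C)C)=C\[C@@H](OC(=O)/C(C)=C/C)C=C=C
F8 | step 13 | (4S,5E,9E)-6,10-bis{[(tert-butyldiphenylsilyl)oxy]methyl}-12-oxododeca-1,2,5,9-tetraen-4-yl (2E)-2-methylbut-2-enoate | O=CC/C(CO[Si](c1ccccc1)(c1ccccc1)C(C)(C)C)=C\CC/C(CO[Si](c1ccccc1)(c1ccccc1)C(C)(C)C)=C\[C@@H](OC(=O)/C(C)=C/C)C=C=C
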